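The data were computed with made-up constants; the scatter is artificial.

Slowness is what we can measure here: starting material leaves over hours. The last reading adds up to 78.3% in the larch run and 99.0% in the cedar run, and a reading scatters by 1 percentage point, so the larch run held material that the columns do not show. We keep books on the charge and, as an assumption of our own, book nothing in that unread form for dawn and autumn.

| setting | larch | cedar | birch | dawn | autumn |
|---|---|---|---|---|---|
| starting material | 10 mM | 10 mM | 5 mM | 10 mM | 10 mM |
| coupling partner | 0.50 equiv | 0.75 equiv | 1 equiv | 1.00 equiv | 1.00 equiv |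
| free catalyst | 15 mol% | 15 mol% | 15 mol% | 15 mol% | 15 mol% |
| second catalyst | 5 mol% | 5 mol% | 5 mol% | 5 mol% | 5 mol% |
| temperature | 20 °C | 39 °C | 20 °C | 43 °C | 35 °C |
| remark | run made earlier | run made earlier | run made earlier |  |  |
| time |  |  |  | 6.0 h | 6.0 h |

| run | time / h | starting material / % | target / % | side product / % | over-reaction product / % |
|---|---|---|---|---|---|
| larch | 1.00 | 87.3 | 5.4 | 0 | 0 |
| larch | 3.00 | 64.7 | 21.5 | 0.9 | 4.6 |
| larch | 5.00 | 51.0 | 29.5 | 1.2 | 6.3 |
| larch | 8.00 | 32.8 | 29.9 | 7.1 | 15.6 |
| larch | 12.0 | 23.1 | 23.3 | 11.1 | 26.6 |
| larch | 15.0 | 16.4 | 17.2 | 15.5 | 29.2 |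
| cedar | 0.500 | 76.7 | 13.3 | 1.6 | 1.8 |
| cedar | 1.00 | 58.2 | 21.7 | 1.8 | 11.3 |
| cedar | 1.50 | 44.0 | 22.0 | 4.8 | 21.5 |
| cedar | 2.50 | 24.3 | 17.9 | 8.9 | 42.3 |
| cedar | 4.00 | 12.7 | 8.7 | 15.4 | 63.8 |
| cedar | 8.00 | 3.2 | 0 | 21.2 | 74.6 |
| birch | 1.00 | 93.1 | 2.4 | 0.9 | 0 |
| birch | 2.00 | 87.3 | 8.1 | 0.3 | 0.1 |
| birch | 4.00 | 76.9 | 18.8 | 1.5 | 1.3 |
| birch | 8.00 | 56.4 | 25.3 | 2.8 | 11.1 |
| birch | 15.0 | 36.7 | 29.9 | 4.3 | 25.9 |

(each reading ± 1 percentage point)

- the numbers in the tables scatter with a standard deviation of 1 points

1. which of these there is most of at the end, counted by the starting material in it, dawn (starting material / over-reaction product / side product / target)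
2. which of these there is most of at the end, counted by the starting material in it, autumn (starting material / over-reaction product / side product / target)
3. final amount of the leader among these, as a percentage of the starting material charged, in dawn
4. final amount of the leader among these, as a percentage of the starting material charged, in autumn

The first ledger entry is what remains. We call the first-order constant of starting material loss the clearing constant, the field's pseudo-first-order constant, so the fraction left is exp(−constant × time). The last useful readings give 0.121 /h for larch and 0.566 /h for cedar. Birch has the partner concentration of larch but half the catalyst concentrations, and its 0.0668 /h is about half of larch's. The second catalyst and the starting material were halved along with the free catalyst, so we assume, without a run that separates them, that this proportionality belongs to the free catalyst. Taking the logarithm as straight in temperature gives a clearing constant of 0.409 /h for autumn and 0.784 /h for dawn. By this reckoning, after 6.0 h, autumn keeps 8.59% and dawn 0.906%.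

The second entry is side product. Its reading-based share of what has left is 2.45% in larch, a loose value given the scatter, and 11.8% in cedar. Taken the same way in temperature, this books 7.72% for autumn, which lies between the two runs, and 16.2% for dawn, an extrapolation beyond the cedar run's 39 °C.

The third entry is target. At the flat top of its curve, making equals losing, which gives a loss constant of 0.129 /h in larch and 0.999 /h in cedar. With the consecutive-reaction formula, autumn holds about 10.2% and dawn about 0.782%.

The books close on over-reaction product, which takes the rest: 73.4% in autumn and 82.1% in dawn.

The forecast also names over-reaction product for dawn and over-reaction product for autumn, at 84% and 71%, and says of the starting material's decay: “It scales with catalyst concentration”.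

The flasks give over-reaction product at 84.0% in dawn and over-reaction product at 71.1% in autumn, where 8.33% of starting material remains.

    starting material + free catalyst ⇌ free catalyst + open intermediate (K = 1.27, k = 4.78 /M/min, Ea = 55.0 kJ/mol, ΔH = −23.0 kJ/mol)
    open intermediate → side product (k = 0.0142 /min, Ea = 103 kJ/mol)
    coupling partner + catalyst intermediate → second catalyst + target (k = 70.9 /M/min, Ea = 63.0 kJ/mol)
    second catalyst + open intermediate ⇌ catalyst intermediate (K = 3000 /M, k = 567 /M/min, Ea = 38.0 kJ/mol, ΔH = 4.00 kJ/mol)
    target → over-reaction product (k = 0.00981 /min, Ea = 96.0 kJ/mol)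
    (constants at 35 °C)

A neighbouring flask repeats autumn with 6 mol% of free catalyst instead of 15 mol%. Its clearing constant scales to 0.163 /h, so 37.6% of the starting material should remain after 6.0 h. That flask holds 36.0%, with 4.44% of side product, 12.5% of target and 46.1% of over-reaction product.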